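**Plan**

1. Numbering (germacrane): carbocycle C1–C10, C14 = methyl on C10, C15 = methyl on C4, side chain C11(=C13H2)–C12(=O)–O–C6.
2. Cuts: O6–C12 and C11–C12 (lactone from carbonylation of a 1-bromovinyl group), the angelate, then ring bond C7–C8 by a retro-Claisen. This opens the ten-membered carbocycle to a twelve-membered 2-methylene oxacycle (C9–O–C13), i.e. the lactone of a C9 acid with the C13 allylic alcohol. Last cuts: C3–C4 and the ester C9–O.
3. Enabling feature: in the carbocycle, C9(O)–C8H2–C7–C11(=C13H2) is a γ,δ-unsaturated carbonyl array. C8 is the only ring atom that can be supplied from outside the precursor ring, and the quaternary C10 forces the enol ether to be exocyclic.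
4. Forward: hydroxy acid (C9, C10, C1–C3) and bromo-iodo dienediol (C4–C7, C11, C13) are joined as an ester; Nozaki–Hiyama–Kishi closure of C3–C4 gives the 12-membered lactone; methylenation and ring contraction give the 10-membered ring; C9 reduction, angelate, carbonylation and closure of the five-membered lactone follow.
5. Stereochemistry: C10 from (R)-lactic acid (dioxolanone alkylation), C6 from catalytic asymmetric alkynylation, C3 from CBS reduction, C7 relayed from C6 in the Claisen step, C9 relayed from C10 (Felkin–Anh). Both Z-alkenes come from hydroxyl-directed trans-hydroalumination.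

Key step: step 17

Remark: in step 6 the ligand antipode is the one that delivers the alkynyl group to the Si face of the aldehyde; it is taken to be the (S,S) ligand, and the enantiomeric ligand is used if the facial preference is the opposite one.

**Route**

Step 1
Reactants: 1 (R)-lactic acid; 2 pivalaldehyde
Product: 3 (2R,5R)-2-tert-butyl-5-methyl-1,3-dioxolan-4-one (cis)
Conditions: p-TsOH (cat.), H2SO4 (cat.), pentane, reflux, Dean–Stark; recrystallisation
Reagents that add atoms: none
Why: Acid-catalysed acetalisation of the α-hydroxy acid (first stage of self-regeneration of stereocentres) should give the thermodynamically preferred cis-dioxolanone, which stores the lactate configuration in the acetal carbon.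

Step 2
Reactants: 3 (2R,5R)-2-tert-butyl-5-methyl-1,3-dioxolan-4-one; 4 propargyl bromide
Product: 6 (2R,5S)-2-tert-butyl-5-methyl-5-(prop-2-yn-1-yl)-1,3-dioxolan-4-one, via lithium enolate 5 (not isolated)
Conditions: LDA, THF, −78 °C; then 4, −78 → −30 °C
Reagents that add atoms: none
Why: Enolate alkylation in which the tert-butyl group shields one face of the planar enolate, so the propargyl group should enter anti to it and set the quaternary C10 with overall retention.

Step 3
Reactants: 6 (2R,5S)-2-tert-butyl-5-methyl-5-(prop-2-yn-1-yl)-1,3-dioxolan-4-one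
Product: 7 (2S)-2-hydroxy-2-methylpent-4-ynoic acid
Conditions: LiOH, THF/H2O, rt; then 1 M HCl
Reagents that add atoms: lithium hydroxide, [Li+].[OH-]
Why: Saponification of the acetal-lactone should release the free α-hydroxy acid and pivalaldehyde without touching the quaternary centre.

Step 4
Reactants: 8 but-2-yn-1-ol
Product: 10 (Z)-3-iodobut-2-en-1-ol, via alkenylalanate 9 (not isolated)
Conditions: Red-Al, THF, 0 °C → rt; then I2, THF, −78 → 0 °C
Reagents that add atoms: iodine, II
Why: Hydroxyl-directed trans-hydroalumination of the propargylic alcohol places aluminium on the distal carbon in a five-membered alanate, and iodinolysis with retention should give the Z-iodoalkene (future C4=C5).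

Step 5
Reactants: 10 (Z)-3-iodobut-2-en-1-ol
Product: 11 (Z)-3-iodobut-2-enal
Conditions: MnO2, CH2Cl2, rt, dark
Reagents that add atoms: none
Why: Allylic oxidation with manganese dioxide is neutral and should keep the Z-geometry of the β-iodo enal.

Step 6
Reactants: 11 (Z)-3-iodobut-2-enal; 12 tert-butyldimethyl(prop-2-yn-1-yloxy)silane
Product: 14 (4R,5Z)-1-(tert-butyldimethylsilyloxy)-6-iodohept-5-en-2-yn-4-ol, via alkynylzinc 13 (not isolated)
Conditions: 12 (3 equiv), Me2Zn (3 equiv), (S,S)-ProPhenol (20 mol%), Ph3P=O (40 mol%), toluene, 0 → 4 °C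
Reagents that add atoms: none
Why: Zinc–ProPhenol-catalysed enantioselective alkynylation, a type established for enals, should add the alkynylzinc to the Si face of the aldehyde inside the dinuclear zinc catalyst and set C6.

Step 7
Reactants: 14 (4R,5Z)-1-(tert-butyldimethylsilyloxy)-6-iodohept-5-en-2-yn-4-ol
Product: 16 (2Z,4S,5Z)-2-bromo-1-(tert-butyldimethylsilyloxy)-6-iodohepta-2,5-dien-4-ol, via alkenylalanate 15 (not isolated)
Conditions: Red-Al, THF, −20 → 0 °C; then NBS, −78 °C
Reagents that add atoms: N-bromosuccinimide, O=C1CCC(=O)N1Br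
Why: A second carbinol-directed trans-hydroalumination, now of the C7≡C11 alkyne, followed by brominolysis with retention should give the bromoalkene with bromine cis to C6, the silyl ether being non-directing and the alkenyl iodide inert at this temperature.

Step 8
Reactants: 16 (2Z,4S,5Z)-2-bromo-1-(tert-butyldimethylsilyloxy)-6-iodohepta-2,5-dien-4-ol
Product: 17 (2Z,4S,5Z)-2-bromo-6-iodohepta-2,5-diene-1,4-diol
Conditions: TBAF, THF, 0 °C
Reagents that add atoms: none
Why: Fluoride desilylation should free the primary allylic alcohol (C13–OH); the trans relation of C13 and C6 on the alkene excludes cyclisation.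

Step 9
Reactants: 7 (2S)-2-hydroxy-2-methylpent-4-ynoic acid; 17 (2Z,4S,5Z)-2-bromo-6-iodohepta-2,5-diene-1,4-diol
Product: 18 (2Z,4S,5Z)-2-bromo-4-hydroxy-6-iodohepta-2,5-dien-1-yl (2S)-2-hydroxy-2-methylpent-4-ynoate
Conditions: PPh3, DIAD, THF, 0 °C → rt
Reagents that add atoms: none
Why: Mitsunobu esterification should activate the primary allylic alcohol in preference to the hindered bis-allylic secondary one, while the hindered acid acts only as the nucleophile and its tertiary hydroxyl stays inert.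

Step 10
Reactants: 18 (2Z,4S,5Z)-2-bromo-4-hydroxy-6-iodohepta-2,5-dien-1-yl (2S)-2-hydroxy-2-methylpent-4-ynoate
Product: 19 (2Z,4S,5Z)-2-bromo-6-iodo-4-(triethylsilyloxy)hepta-2,5-dien-1-yl (2S)-2-methyl-2-(triethylsilyloxy)pent-4-ynoate
Conditions: TESOTf, 2,6-lutidine, CH2Cl2, −78 → 0 °C
Reagents that add atoms: triethylsilyl trifluoromethanesulfonate, CC[Si](CC)(CC)OS(=O)(=O)C(F)(F)F
Why: Silyl triflate silylation should cap both the secondary C6 and the tertiary C10 hydroxyl in one operation; the bulky C10 silyl ether later serves as the non-chelating group for C9.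

Step 11
Reactants: 19 (2Z,4S,5Z)-2-bromo-6-iodo-4-(triethylsilyloxy)hepta-2,5-dien-1-yl (2S)-2-methyl-2-(triethylsilyloxy)pent-4-ynoate
Product: 21 (2Z,4S,5Z)-2-bromo-6-iodo-4-(triethylsilyloxy)hepta-2,5-dien-1-yl (2S)-2-methyl-5-oxo-2-(triethylsilyloxy)pentanoate, via alkenylborane 20 (not isolated)
Conditions: Cy2BH (from BH3·SMe2 and cyclohexene), THF, 0 °C; then H2O2, pH 7 phosphate buffer, 0 °C → rt
Reagents that add atoms: hydrogen peroxide, OO
Why: Anti-Markovnikov hydroboration of the terminal alkyne with a hindered dialkylborane and buffered oxidation should give the C3 aldehyde, the trisubstituted haloalkenes being far less reactive toward the borane.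

Step 12
Reactants: 21 (2Z,4S,5Z)-2-bromo-6-iodo-4-(triethylsilyloxy)hepta-2,5-dien-1-yl (2S)-2-methyl-5-oxo-2-(triethylsilyloxy)pentanoate
Product: 22 (3S,7Z,9R,10Z)-11-bromo-6-hydroxy-3,7-dimethyl-3,9-bis(triethylsilyloxy)-1-oxacyclododeca-7,10-dien-2-one (both C6 epimers)
Conditions: CrCl2 (10 equiv), NiCl2 (cat.), DMSO/THF, rt, 2 mM
Reagents that add atoms: none
Why: Nozaki–Hiyama–Kishi macrocyclisation should join the alkenyl iodide (C4) to the aldehyde (C3) with retention of the Z-geometry and close the 12-membered lactone; the alkenyl bromide is much slower toward nickel(0), and the unselective new carbinol is corrected in steps 13–14.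

Step 13
Reactants: 22 (3S,7Z,9R,10Z)-11-bromo-6-hydroxy-3,7-dimethyl-3,9-bis(triethylsilyloxy)-1-oxacyclododeca-7,10-dien-2-one
Product: 23 (3S,7Z,9R,10Z)-11-bromo-3,7-dimethyl-3,9-bis(triethylsilyloxy)-1-oxacyclododeca-7,10-diene-2,6-dione
Conditions: Dess–Martin periodinane, NaHCO3, CH2Cl2, 0 °C → rt
Reagents that add atoms: none
Why: Buffered Dess–Martin oxidation should convert both epimers into one Z-enone without isomerising the alkene.

Step 14
Reactants: 23 (3S,7Z,9R,10Z)-11-bromo-3,7-dimethyl-3,9-bis(triethylsilyloxy)-1-oxacyclododeca-7,10-diene-2,6-dione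
Product: 24 (3S,6S,7Z,9R,10Z)-11-bromo-6-hydroxy-3,7-dimethyl-3,9-bis(triethylsilyloxy)-1-oxacyclododeca-7,10-dien-2-one
Conditions: (R)-Me-CBS oxazaborolidine, catecholborane, toluene, −78 °C
Reagents that add atoms: none
Why: Corey–Bakshi–Shibata reduction under catalyst control, with the α-methyl alkenyl arm as the large group and the CH2 arm as the small one, should give the (S)-carbinol at C3 by 1,2-reduction.

Step 15
Reactants: 24 (3S,6S,7Z,9R,10Z)-11-bromo-6-hydroxy-3,7-dimethyl-3,9-bis(triethylsilyloxy)-1-oxacyclododeca-7,10-dien-2-one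
Product: 25 (3S,6S,7Z,9R,10Z)-11-bromo-6-(tert-butyldimethylsilyloxy)-3,7-dimethyl-3,9-bis(triethylsilyloxy)-1-oxacyclododeca-7,10-dien-2-one
Conditions: TBSOTf, 2,6-lutidine, CH2Cl2, −78 °C
Reagents that add atoms: tert-butyldimethylsilyl trifluoromethanesulfonate, CC(C)(C)[Si](C)(C)OS(=O)(=O)C(F)(F)F
Why: Silylation of the C3 carbinol should leave the lactone as the only carbonyl group and the only site reactive toward the titanium methylidene.

Step 16
Reactants: 25 (3S,6S,7Z,9R,10Z)-11-bromo-6-(tert-butyldimethylsilyloxy)-3,7-dimethyl-3,9-bis(triethylsilyloxy)-1-oxacyclododeca-7,10-dien-2-one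
Product: 26 (3S,6S,7Z,9R,10Z)-11-bromo-6-(tert-butyldimethylsilyloxy)-3,7-dimethyl-2-methylidene-3,9-bis(triethylsilyloxy)-1-oxacyclododeca-7,10-diene
Conditions: Tebbe reagent, pyridine, THF/toluene, −40 → 0 °C; filtration through basic alumina
Reagents that add atoms: Tebbe reagent, C[Al-]1(C)C[Ti]([Cl+]1)(C1C=CC=C1)C1C=CC=C1
Why: Tebbe methylenation of a lactone should give the exocyclic enol ether (C8 introduced) below the temperature of the sigmatropic shift, and the quaternary C10 allows no other enol ether isomer.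

Step 17
Reactants: 26 (3S,6S,7Z,9R,10Z)-11-bromo-6-(tert-butyldimethylsilyloxy)-3,7-dimethyl-2-methylidene-3,9-bis(triethylsilyloxy)-1-oxacyclododeca-7,10-diene
Product: 27 (3R,4R,5Z,7S,10S)-3-(1-bromoethenyl)-7-(tert-butyldimethylsilyloxy)-6,10-dimethyl-4,10-bis(triethylsilyloxy)cyclodec-5-en-1-one
Conditions: toluene, 2,6-di-tert-butylpyridine (cat.), base-washed sealed tube, 135 °C
Reagents that add atoms: none
Why: Proposed new method: a thermal [3,3]-sigmatropic (Claisen) shift within the 12-membered allyl vinyl ether forms C7–C8 while O–C13 breaks, so that the oxygen, C13 and C11 leave the ring and the exocyclic C8 enters it, which contracts the oxacyclododecadiene to the cyclodecenone with the C9 ketone and the 1-bromovinyl group already in place. The closest known reaction types are the Claisen ring expansion of lactone-derived 2-methylene-6-vinyl oxacycles and the Ireland–Claisen ring contraction of macrolactones; here the enol ether double bond is exocyclic and the allyl unit endocyclic, which is why two ring atoms are lost and not four. The ten-membered ring closes by C–C bond formation through a chair-like six-centre array that is bridged 1,3 by the seven-atom chain C10–C1–C2–C3–C4–C5–C6 (a bicyclo[7.3.1]-type transition state), with suprafacial attack of C8 on C7. The new stereocentre C7 is controlled by C6: allylic 1,3-strain with the cis bromine holds H6 in the alkene plane, so C8 should add anti to the C6–O bond, on the face carrying the C5 arm to which it is tethered, and this gives the 6,7-trans relation of the later lactone. The step needs the concerted [3,3] path to win over ionisation with [1,3] recombination, and it needs one π-face; the neutral base-buffered medium, the quaternary C10 and the bromine substituent should secure both.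

Step 18
Reactants: 27 (3R,4R,5Z,7S,10S)-3-(1-bromoethenyl)-7-(tert-butyldimethylsilyloxy)-6,10-dimethyl-4,10-bis(triethylsilyloxy)cyclodec-5-en-1-one
Product: 28 (1S,3R,4R,5Z,7S,10S)-3-(1-bromoethenyl)-7-(tert-butyldimethylsilyloxy)-6,10-dimethyl-4,10-bis(triethylsilyloxy)cyclodec-5-en-1-ol
Conditions: L-Selectride, THF, −78 °C
Reagents that add atoms: none
Why: Felkin–Anh (non-chelation) reduction in which the bulky hydride should attack anti to the C10–OSiEt3 bond and past the C10 methyl group, giving the 9S carbinol (9,10-syn diol pattern).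

Step 19
Reactants: 28 (1S,3R,4R,5Z,7S,10S)-3-(1-bromoethenyl)-7-(tert-butyldimethylsilyloxy)-6,10-dimethyl-4,10-bis(triethylsilyloxy)cyclodec-5-en-1-ol; 29 angelic acid
Product: 31 (1S,3R,4R,5Z,7S,10S)-3-(1-bromoethenyl)-7-(tert-butyldimethylsilyloxy)-6,10-dimethyl-4,10-bis(triethylsilyloxy)cyclodec-5-en-1-yl (2Z)-2-methylbut-2-enoate, via mixed anhydride 30 (not isolated)
Conditions: 29, 2,4,6-trichlorobenzoyl chloride, Et3N, toluene, rt; then 28, toluene, 80 °C (no DMAP)
Reagents that add atoms: none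
Why: Yamaguchi-type mixed-anhydride acylation without a nucleophilic catalyst should transfer the angeloyl group without Z→E isomerisation to the tiglate, and because no alkoxide is formed the neighbouring silyl group should not migrate.

Step 20
Reactants: 31 (1S,3R,4R,5Z,7S,10S)-3-(1-bromoethenyl)-7-(tert-butyldimethylsilyloxy)-6,10-dimethyl-4,10-bis(triethylsilyloxy)cyclodec-5-en-1-yl (2Z)-2-methylbut-2-enoate
Product: 32 methyl 2-[(1S,2R,3Z,5S,8S,9S)-5-(tert-butyldimethylsilyloxy)-4,8-dimethyl-9-{[(2Z)-2-methylbut-2-enoyl]oxy}-2,8-bis(triethylsilyloxy)cyclodec-3-en-1-yl]prop-2-enoate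
Conditions: Pd(OAc)2 (10 mol%), PPh3 (30 mol%), CO (1 atm), MeOH, Et3N, DMF, 60 °C
Reagents that add atoms: carbon monoxide, [C-]#[O+]; methanol, CO
Why: Palladium-catalysed alkoxycarbonylation of the 1,1-disubstituted alkenyl bromide should install C12 as the acrylate ester while C6 is still silylated, so that no allylic ester is exposed to palladium(0).

Step 21
Reactants: 32 methyl 2-[(1S,2R,3Z,5S,8S,9S)-5-(tert-butyldimethylsilyloxy)-4,8-dimethyl-9-{[(2Z)-2-methylbut-2-enoyl]oxy}-2,8-bis(triethylsilyloxy)cyclodec-3-en-1-yl]prop-2-enoate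
Product: 34 target germacranolide (3S,6R,7S,9S,10S,4Z)-9-angeloyloxy-3,10-dihydroxygermacra-4,11(13)-dien-12,6-olide, via triol ester 33 (not isolated)
Conditions: HF·pyridine, pyridine, THF, 0 °C → rt; then PPTS (cat.), CH2Cl2, rt
Reagents that add atoms: none
Why: Fluoride-mediated global desilylation followed by acid-catalysed lactonisation of the γ-hydroxy acrylate should close the trans-fused α-methylene-γ-butyrolactone; only O6 can reach the methyl ester in a five-membered transition state.

**Compound list**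

1 | (R)-lactic acid, (2R)-2-hydroxypropanoic acid | C[C@@H](O)C(=O)O | starting material
2 | pivalaldehyde (2,2-dimethylpropanal) | CC(C)(C)C=O | starting material
3 | (2R,5R)-2-tert-butyl-5-methyl-1,3-dioxolan-4-one (cis) | C[C@H]1O[C@@H](C(C)(C)C)OC1=O | intermediate
4 | propargyl bromide (3-bromoprop-1-yne) | C#CCBr | starting material
5 | lithium enolate of 3, lithium (2R)-2-tert-butyl-5-methyl-1,3-dioxol-4-olate | CC1=C([O-])O[C@H](C(C)(C)C)O1.[Li+] | intermediate
6 | (2R,5S)-2-tert-butyl-5-methyl-5-(prop-2-yn-1-yl)-1,3-dioxolan-4-one | C#CC[C@]1(C)O[C@@H](C(C)(C)C)OC1=O | intermediate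
7 | (2S)-2-hydroxy-2-methylpent-4-ynoic acid | C#CC[C@](C)(O)C(=O)O | intermediate
8 | but-2-yn-1-ol | CC#CCO | starting material
9 | cyclic sodium alkenylalanate from 8 (five-membered O–Al–C=C–C ring, two 2-methoxyethoxy groups on Al) | CC1=CCO[Al-]1(OCCOC)OCCOC.[Na+] | intermediate
10 | (Z)-3-iodobut-2-en-1-ol | C/C(I)=C/CO | intermediate
11 | (Z)-3-iodobut-2-enal | C/C(I)=C/C=O | intermediate
12 | tert-butyldimethyl(prop-2-yn-1-yloxy)silane | C#CCO[Si](C)(C)C(C)(C)C | starting material
13 | [3-(tert-butyldimethylsilyloxy)prop-1-yn-1-yl](methyl)zinc | C[Zn]C#CCO[Si](C)(C)C(C)(C)C | intermediate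
14 | (4R,5Z)-1-(tert-butyldimethylsilyloxy)-6-iodohept-5-en-2-yn-4-ol | C/C(I)=C/[C@@H](O)C#CCO[Si](C)(C)C(C)(C)C | intermediate
15 | cyclic sodium alkenylalanate from 14 (Al on C2, bound to the C4 oxygen) | C/C(I)=C/[C@@H]1C=C(CO[Si](C)(C)C(C)(C)C)[Al-](OCCOC)(OCCOC)O1.[Na+] | intermediate
16 | (2Z,4S,5Z)-2-bromo-1-(tert-butyldimethylsilyloxy)-6-iodohepta-2,5-dien-4-ol | C/C(I)=C/[C@@H](O)/C=C(\Br)CO[Si](C)(C)C(C)(C)C | intermediate
17 | (2Z,4S,5Z)-2-bromo-6-iodohepta-2,5-diene-1,4-diol | C/C(I)=C/[C@@H](O)/C=C(\Br)CO | intermediate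
18 | (2Z,4S,5Z)-2-bromo-4-hydroxy-6-iodohepta-2,5-dien-1-yl (2S)-2-hydroxy-2-methylpent-4-ynoate | C#CC[C@](C)(O)C(=O)OC/C(Br)=C/[C@H](O)/C=C(/C)I | intermediate
19 | (2Z,4S,5Z)-2-bromo-6-iodo-4-(triethylsilyloxy)hepta-2,5-dien-1-yl (2S)-2-methyl-2-(triethylsilyloxy)pent-4-ynoate | C#CC[C@](C)(O[Si](CC)(CC)CC)C(=O)OC/C(Br)=C/[C@H](O[Si](CC)(CC)CC)/C=C(/C)I | intermediate
20 | (E)-alkenyl(dicyclohexyl)borane from 19 (boron on the former alkyne terminus) | C1CCCCC1B(C1CCCCC1)/C=C/C[C@](C)(O[Si](CC)(CC)CC)C(=O)OC/C(Br)=C/[C@H](O[Si](CC)(CC)CC)/C=C(/C)I | intermediate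
21 | (2Z,4S,5Z)-2-bromo-6-iodo-4-(triethylsilyloxy)hepta-2,5-dien-1-yl (2S)-2-methyl-5-oxo-2-(triethylsilyloxy)pentanoate | O=CCC[C@](C)(O[Si](CC)(CC)CC)C(=O)OC/C(Br)=C/[C@H](O[Si](CC)(CC)CC)/C=C(/C)I | intermediate
22 | (3S,7Z,9R,10Z)-11-bromo-6-hydroxy-3,7-dimethyl-3,9-bis(triethylsilyloxy)-1-oxacyclododeca-7,10-dien-2-one, both C6 epimers | OC1CC[C@](C)(O[Si](CC)(CC)CC)C(=O)OC/C(Br)=C/[C@H](O[Si](CC)(CC)CC)/C=C1/C | intermediate
23 | (3S,7Z,9R,10Z)-11-bromo-3,7-dimethyl-3,9-bis(triethylsilyloxy)-1-oxacyclododeca-7,10-diene-2,6-dione | O=C1CC[C@](C)(O[Si](CC)(CC)CC)C(=O)OC/C(Br)=C/[C@H](O[Si](CC)(CC)CC)/C=C1/C | intermediate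
24 | (3S,6S,7Z,9R,10Z)-11-bromo-6-hydroxy-3,7-dimethyl-3,9-bis(triethylsilyloxy)-1-oxacyclododeca-7,10-dien-2-one | O[C@H]1CC[C@](C)(O[Si](CC)(CC)CC)C(=O)OC/C(Br)=C/[C@H](O[Si](CC)(CC)CC)/C=C1/C | intermediate
25 | (3S,6S,7Z,9R,10Z)-11-bromo-6-(tert-butyldimethylsilyloxy)-3,7-dimethyl-3,9-bis(triethylsilyloxy)-1-oxacyclododeca-7,10-dien-2-one | CC(C)(C)[Si](C)(C)O[C@H]1CC[C@](C)(O[Si](CC)(CC)CC)C(=O)OC/C(Br)=C/[C@H](O[Si](CC)(CC)CC)/C=C1/C | intermediate
26 | (3S,6S,7Z,9R,10Z)-11-bromo-6-(tert-butyldimethylsilyloxy)-3,7-dimethyl-2-methylidene-3,9-bis(triethylsilyloxy)-1-oxacyclododeca-7,10-diene | CC(C)(C)[Si](C)(C)O[C@H]1CC[C@](C)(O[Si](CC)(CC)CC)C(=C)OC/C(Br)=C/[C@H](O[Si](CC)(CC)CC)/C=C1/C | intermediate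
27 | (3R,4R,5Z,7S,10S)-3-(1-bromoethenyl)-7-(tert-butyldimethylsilyloxy)-6,10-dimethyl-4,10-bis(triethylsilyloxy)cyclodec-5-en-1-one | C=C(Br)[C@@H]1CC(=O)[C@@](C)(O[Si](CC)(CC)CC)CC[C@H](O[Si](C)(C)C(C)(C)C)/C(C)=C\[C@H]1O[Si](CC)(CC)CC | intermediate
28 | (1S,3R,4R,5Z,7S,10S)-3-(1-bromoethenyl)-7-(tert-butyldimethylsilyloxy)-6,10-dimethyl-4,10-bis(triethylsilyloxy)cyclodec-5-en-1-ol | C=C(Br)[C@@H]1C[C@H](O)[C@@](C)(O[Si](CC)(CC)CC)CC[C@H](O[Si](C)(C)C(C)(C)C)/C(C)=C\[C@H]1O[Si](CC)(CC)CC | intermediate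
29 | angelic acid, (2Z)-2-methylbut-2-enoic acid | C/C=C(/C)C(=O)O | starting material
30 | (2Z)-2-methylbut-2-enoic 2,4,6-trichlorobenzoic anhydride | C/C=C(/C)C(=O)OC(=O)c1c(Cl)cc(Cl)cc1Cl | intermediate
31 | (1S,3R,4R,5Z,7S,10S)-3-(1-bromoethenyl)-7-(tert-butyldimethylsilyloxy)-6,10-dimethyl-4,10-bis(triethylsilyloxy)cyclodec-5-en-1-yl (2Z)-2-methylbut-2-enoate | C=C(Br)[C@@H]1C[C@H](OC(=O)/C(C)=C\C)[C@@](C)(O[Si](CC)(CC)CC)CC[C@H](O[Si](C)(C)C(C)(C)C)/C(C)=C\[C@H]1O[Si](CC)(CC)CC | intermediate
32 | methyl 2-[(1S,2R,3Z,5S,8S,9S)-5-(tert-butyldimethylsilyloxy)-4,8-dimethyl-9-{[(2Z)-2-methylbut-2-enoyl]oxy}-2,8-bis(triethylsilyloxy)cyclodec-3-en-1-yl]prop-2-enoate | C=C(C(=O)OC)[C@@H]1C[C@H](OC(=O)/C(C)=C\C)[C@@](C)(O[Si](CC)(CC)CC)CC[C@H](O[Si](C)(C)C(C)(C)C)/C(C)=C\[C@H]1O[Si](CC)(CC)CC | intermediate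
33 | methyl 2-[(1S,2R,3Z,5S,8S,9S)-2,5,8-trihydroxy-4,8-dimethyl-9-{[(2Z)-2-methylbut-2-enoyl]oxy}cyclodec-3-en-1-yl]prop-2-enoate | C=C(C(=O)OC)[C@@H]1C[C@H](OC(=O)/C(C)=C\C)[C@@](C)(O)CC[C@H](O)/C(C)=C\[C@H]1O | intermediate
34 | target, (3S,6R,7S,9S,10S,4Z)-9-angeloyloxy-3,10-dihydroxygermacra-4,11(13)-dien-12,6-olide | C=C1C(=O)O[C@@H]2/C=C(/C)[C@@H](O)CC[C@](C)(O)[C@@H](OC(=O)/C(C)=C\C)C[C@@H]12 | target

**Totals and risks**

Total step count: 21. Longest linear sequence: 18 steps (8 → 34, steps 4–21).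

Steps most likely to fail:

Step 17 (Proposed new method). The allyl vinyl ether may ionise and recombine by a [1,3] path, or the bridged transition state may not be reached below the decomposition temperature. In the fallback the sigmatropic shift is run on an open chain and the ten-membered ring is closed afterwards by known chemistry. It sets out from 19: Tebbe methylenation should give the acyclic allyl vinyl ether F1, and heating in toluene at 110 °C should give by an ordinary Claisen rearrangement the γ,δ-unsaturated ketone F2, with C7 set anti to the C6 silyloxy group. L-Selectride should give the Felkin–Anh alcohol F3, and acylation with mixed anhydride 30 the angelate F4. Cy2BH then buffered H2O2 should give the aldehyde F5, and Nozaki–Hiyama–Kishi cyclisation at high dilution should close C3–C4 to the ten-membered allylic alcohol F6. Dess–Martin oxidation to the enone F7, (R)-CBS reduction to the (3S)-alcohol F8 and silylation with TBSOTf bring the route back at 31.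

Step 18. The hydride may be delivered to the wrong face because the conformation of the ten-membered ring, and not Felkin–Anh control, decides which carbonyl face is exposed. In the fallback stereocontrol is moved from the substrate to a catalyst: 27 is reduced with catecholborane and the (R)-Me-CBS oxazaborolidine, for which the quaternary C10 side is the large group and C8H2 the small one, and the route is rejoined at 28. This fallback makes no new compound (F0).

Step 19. Acylation of the neopentyl-type C9 carbinol may be slow, and the acyl group may isomerise from Z to E at the temperature needed. In the fallback the Z-alkene is built on the ester by olefination. It sets out from 28: acylation with 2-[bis(2,2,2-trifluoroethoxy)phosphoryl]propanoyl chloride (pyridine, DMAP, CH2Cl2) should give the phosphonopropanoate ester F9, and Still–Gennari olefination with acetaldehyde (KHMDS, 18-crown-6, THF, −78 °C) should give the Z-2-methylbut-2-enoate, which is 31.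

**Further compounds**

F1 | step 17 | (2Z,4S,5Z)-2-bromo-6-iodo-4-(triethylsilyloxy)hepta-2,5-dien-1-yl enol ether of (3S)-3-methyl-3-(triethylsilyloxy)hex-5-yn-2-one (2-alkoxy-1-alkene) | C#CC[C@](C)(O[Si](CC)(CC)CC)C(=C)OC/C(Br)=C/[C@H](O[Si](CC)(CC)CC)/C=C(/C)I
F2 | step 17 | acyclic Claisen ketone, C9 ketone with C8H2 bonded to C7 that carries the 1-bromoethenyl group, (6S,7R,10S) in germacrane numbering | C#CC[C@](C)(O[Si](CC)(CC)CC)C(=O)C[C@@H](C(Br)=C)[C@H](O[Si](CC)(CC)CC)/C=C(/C)I
F3 | step 17 | (9S)-alcohol from F2 | C#CC[C@](C)(O[Si](CC)(CC)CC)[C@@H](O)C[C@@H](C(Br)=C)[C@H](O[Si](CC)(CC)CC)/C=C(/C)I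
F4 | step 17 | C9 angelate of F3 | C#CC[C@](C)(O[Si](CC)(CC)CC)[C@@H](OC(=O)/C(C)=C\C)C[C@@H](C(Br)=C)[C@H](O[Si](CC)(CC)CC)/C=C(/C)I
F5 | step 17 | C3 aldehyde from F4 | O=CCC[C@](C)(O[Si](CC)(CC)CC)[C@@H](OC(=O)/C(C)=C\C)C[C@@H](C(Br)=C)[C@H](O[Si](CC)(CC)CC)/C=C(/C)I
F6 | step 17 | ten-membered allylic alcohol, both C3 epimers | OC1CC[C@](C)(O[Si](CC)(CC)CC)[C@@H](OC(=O)/C(C)=C\C)C[C@@H](C(Br)=C)[C@H](O[Si](CC)(CC)CC)/C=C1/C
F7 | step 17 | ten-membered Z-enone | O=C1CC[C@](C)(O[Si](CC)(CC)CC)[C@@H](OC(=O)/C(C)=C\C)C[C@@H](C(Br)=C)[C@H](O[Si](CC)(CC)CC)/C=C1/C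
F8 | step 17 | ten-membered (3S)-allylic alcohol | O[C@H]1CC[C@](C)(O[Si](CC)(CC)CC)[C@@H](OC(=O)/C(C)=C\C)C[C@@H](C(Br)=C)[C@H](O[Si](CC)(CC)CC)/C=C1/C
F0 | step 18 | none | none
F9 | step 19 | 2-[bis(2,2,2-trifluoroethoxy)phosphoryl]propanoate ester of 28 (both epimers at the phosphonate carbon) | C=C(Br)[C@@H]1C[C@H](OC(=O)C(C)P(=O)(OCC(F)(F)F)OCC(F)(F)F)[C@@](C)(O[Si](CC)(CC)CC)CC[C@H](O[Si](C)(C)C(C)(C)C)/C(C)=C\[C@H]1O[Si](CC)(CC)CC
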